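## Retrosynthetic overview

1. The hydroxyquinone is unveiled last by nitrosodisulfonate oxidation of the free 2-alkyl-4-chloro-5-methylresorcinol; this six-membered ring is the orcinol ring carried through the route.
2. The side chain is cut at the C(OH)–C(Me)= bond: a proposed nickel-catalysed enantioselective reductive coupling of an aryl but-2-yne with a keto aldehyde forms this bond, the 4S carbinol and the E-alkene in one step.
3. The keto aldehyde comes from ozonolysis of (2R,3S,4S)-3-allyl-2,3,4-trimethylcyclohexanone (2-methyl cis, 4-methyl trans to the 3-methyl); C2 is set by enolate methylation and the quaternary C3 by conjugate methylation of (S)-3-allyl-4-methylcyclohexenone.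
4. That enone comes from (S)-4-methylcyclohexenone (conjugate allylation, Saegusa–Ito oxidation), itself from an organocatalytic Michael addition of propanal to methyl vinyl ketone and aldol ring closure; this carbocycle is the only ring built and is formed first.
5. The aryl butyne comes from orcinol: MOM protection, lithiation between the ethers and propargylation, deprotection, chlorination, silylation.

Assumption 1: the (R)-prolinol catalyst of step 1 is taken to give the (S)-aldehyde; if a first run shows the opposite sense, the antipodal catalyst is used and nothing else changes. In step 13, the carbene enantiomer that opens the Re face of the aldehyde is assigned by a first run.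

Assumption 2: the carbene precursor of step 13 is a new compound, taken to be prepared beforehand from enantiopure threo-1,2-diphenylethane-1,2-diamine; as a catalyst it is not counted among the steps.

## Route

Step 1
Reactants: 1 propanal; 2 but-3-en-2-one (methyl vinyl ketone)
Product: 3 (2S)-2-methyl-5-oxohexanal
Conditions: (R)-2-[diphenyl(trimethylsilyloxy)methyl]pyrrolidine (5 mol%), ethyl 3,4-dihydroxybenzoate (20 mol%), neat, 4 °C
Reagents that add atoms: none
Why: Enamine-mediated organocatalytic asymmetric Michael addition, in which the E-enamine of propanal attacks the enone from the face not shielded by the diphenyl(silyloxy)methyl group and so sets the methyl-bearing centre (later ring carbon 4) as S.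

Step 2
Reactants: 3 (2S)-2-methyl-5-oxohexanal
Product: 5 (4S)-4-methylcyclohex-2-en-1-one, via aldol adduct 4 (not isolated)
Conditions: LiOH (10 mol%), i-PrOH, rt
Reagents that add atoms: none
Why: Intramolecular aldol condensation of the methyl ketone onto the aldehyde closes the six-membered enone faster than the α-branched aldehyde enolises, so the stereocentre is kept.

Step 3
Reactants: 5 (4S)-4-methylcyclohex-2-en-1-one
Product: 6 trimethyl{[(3R,4S)-4-methyl-3-(prop-2-en-1-yl)cyclohex-1-en-1-yl]oxy}silane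
Conditions: allylMgBr (1.3 equiv), CuBr·SMe2 (1.3 equiv), TMSCl (2 equiv), THF, −78 °C
Reagents that add atoms: allylmagnesium bromide, C=CC[Mg]Br; chlorotrimethylsilane, C[Si](C)(C)Cl
Why: Conjugate (1,4) addition of allylcopper with in situ silylation gives the regiodefined silyl enol ether, with allyl anti to the 4-methyl group (this new centre is erased in step 4).

Step 4
Reactants: 6 trimethyl{[(3R,4S)-4-methyl-3-(prop-2-en-1-yl)cyclohex-1-en-1-yl]oxy}silane
Product: 7 (4S)-4-methyl-3-(prop-2-en-1-yl)cyclohex-2-en-1-one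
Conditions: Pd(OAc)2 (10 mol%), O2 (1 atm), DMSO, rt
Reagents that add atoms: none
Why: Saegusa–Ito oxidation, in which the C2-bound palladium enolate loses the C3 hydrogen by β-hydride elimination, restores the enone with allyl now on C3 and leaves C4 untouched.

Step 5
Reactants: 7 (4S)-4-methyl-3-(prop-2-en-1-yl)cyclohex-2-en-1-one
Product: 8 {[(3S,4S)-3,4-dimethyl-3-(prop-2-en-1-yl)cyclohex-1-en-1-yl]oxy}trimethylsilane
Conditions: MeMgBr (2 equiv), CuBr·SMe2 (10 mol%), TMSCl (2.5 equiv), HMPA (2.5 equiv), THF, −78 → −40 °C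
Reagents that add atoms: methylmagnesium bromide, C[Mg]Br; chlorotrimethylsilane, C[Si](C)(C)Cl
Why: Copper-catalysed conjugate addition with silyl trapping, in which A(1,2) strain holds the 4-methyl group pseudoaxial so that methyl adds anti to it, creates the quaternary centre (3S) with allyl cis to the 4-methyl group.

Step 6
Reactants: 8 {[(3S,4S)-3,4-dimethyl-3-(prop-2-en-1-yl)cyclohex-1-en-1-yl]oxy}trimethylsilane
Product: 10 (2R,3S,4S)-2,3,4-trimethyl-3-(prop-2-en-1-yl)cyclohexan-1-one, via lithium enolate 9 (not isolated)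
Conditions: MeLi (1.05 equiv), THF, 0 °C; then MeI (5 equiv), DMPU, −78 → −20 °C
Reagents that add atoms: iodomethane, CI
Why: Regiospecific enolate alkylation, in which MeLi cleaves the Si–O bond and MeI attacks C2 on the face opposite the pseudoaxial allyl group and the 4-methyl group, sets C2 as R (methyl cis to the 3-methyl) under kinetic control.

Step 7
Reactants: 10 (2R,3S,4S)-2,3,4-trimethyl-3-(prop-2-en-1-yl)cyclohexan-1-one
Product: 12 2-[(1S,2R,6S)-1,2,6-trimethyl-3-oxocyclohexyl]acetaldehyde, via ozonide 11 (not isolated)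
Conditions: O3, CH2Cl2, −78 °C; then PPh3, −78 °C → rt
Reagents that add atoms: ozone, [O-][O+]=O
Why: Ozonolysis with reductive work-up cleaves only the terminal alkene under neutral conditions, so the α-stereocentre of the ketone is not touched.

Step 8
Reactants: 13 5-methylbenzene-1,3-diol (orcinol)
Product: 15 1,3-bis(methoxymethoxy)-5-methylbenzene, via disodium diolate 14 (not isolated)
Conditions: NaH (2.4 equiv), DMF, 0 °C; then MOMCl (2.3 equiv), 0 °C → rt
Reagents that add atoms: chloromethyl methyl ether, COCCl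
Why: Williamson etherification of the bis-phenoxide installs two MOM ethers that later direct lithiation to the carbon between them.

Step 9
Reactants: 15 1,3-bis(methoxymethoxy)-5-methylbenzene; 16 1-bromobut-2-yne
Product: 18 2-(but-2-yn-1-yl)-1,3-bis(methoxymethoxy)-5-methylbenzene, via aryllithium 17 (not isolated)
Conditions: n-BuLi (1.1 equiv), THF, 0 °C → rt; then 16, −78 °C → rt
Reagents that add atoms: none
Why: Directed ortho-metalation at the position flanked by both MOM ethers, then SN2 alkylation of the aryllithium by the primary propargylic bromide, forms the aryl–CH2 bond.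

Step 10
Reactants: 18 2-(but-2-yn-1-yl)-1,3-bis(methoxymethoxy)-5-methylbenzene
Product: 19 2-(but-2-yn-1-yl)-5-methylbenzene-1,3-diol
Conditions: conc. HCl (cat.), MeOH, 40 °C
Reagents that add atoms: none
Why: Acid-catalysed acetal exchange with methanol removes both MOM groups while the isolated alkyne is inert.

Step 11
Reactants: 19 2-(but-2-yn-1-yl)-5-methylbenzene-1,3-diol
Product: 20 2-(but-2-yn-1-yl)-4-chloro-5-methylbenzene-1,3-diol
Conditions: NCS (1.0 equiv), MeCN, 0 °C → rt
Reagents that add atoms: N-chlorosuccinimide, O=C1CCC(=O)N1Cl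
Why: Electrophilic aromatic chlorination gives one monochloride because the two free ring positions are equivalent by symmetry and both are activated ortho/para by the hydroxyl groups.

Step 12
Reactants: 20 2-(but-2-yn-1-yl)-4-chloro-5-methylbenzene-1,3-diol
Product: 21 {[2-(but-2-yn-1-yl)-4-chloro-5-methyl-1,3-phenylene]bis(oxy)}bis[tert-butyl(dimethyl)silane]
Conditions: TBSOTf (2.4 equiv), 2,6-lutidine (3 equiv), CH2Cl2, 0 °C → rt
Reagents that add atoms: tert-butyldimethylsilyl trifluoromethanesulfonate, CC(C)(C)[Si](C)(C)OS(=O)(=O)C(F)(F)F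
Why: O-Silylation of both hindered phenols gives fluoride-labile ethers that tolerate zerovalent nickel and silane.

Step 13
Reactants: 12 2-[(1S,2R,6S)-1,2,6-trimethyl-3-oxocyclohexyl]acetaldehyde; 21 {[2-(but-2-yn-1-yl)-4-chloro-5-methyl-1,3-phenylene]bis(oxy)}bis[tert-butyl(dimethyl)silane]
Product: 22 (2R,3S,4S)-3-[(2S,3E)-5-{2,6-bis[(tert-butyldimethylsilyl)oxy]-3-chloro-4-methylphenyl}-3-methyl-2-[(triethylsilyl)oxy]pent-3-en-1-yl]-2,3,4-trimethylcyclohexan-1-one
Conditions: Ni(cod)2 [bis(cycloocta-1,5-diene)nickel] (10 mol%), trans-1,3-bis(3,5-di-tert-butylphenyl)-4,5-diphenyl-4,5-dihydro-1H-imidazol-3-ium tetrafluoroborate (11 mol%, the enantiomer that furnishes the S carbinol), KOt-Bu (10 mol%), Et3SiH (2 equiv), THF, rt, slow addition of 12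
Reagents that add atoms: triethylsilane, CC[SiH](CC)CC
Why: Proposed new method: zerovalent nickel carrying a small C2-symmetric carbene binds alkyne and aldehyde and undergoes oxidative cyclization to an oxanickelacyclopentene in which the C–C bond forms at the methyl-bearing alkyne carbon (the bulky arylmethyl group sits next to nickel, where the ortho-unsubstituted N-aryl carbene leaves room, and away from the neopentyl-type aldehyde substituent), the twisted 3,5-di-tert-butylphenyl walls expose the Re face of the aldehyde to set the carbinol as S, and Si–H σ-bond metathesis followed by C–H reductive elimination gives the E-alkene by cis addition of H and the carbinol carbon, while the ketone and the hindered electron-rich aryl chloride are expected to react far more slowly at rt; the closest known reaction type is the nickel–carbene/silane reductive coupling of aldehydes with alkynes, whose combined regio- and enantiocontrol has not been shown for a methyl/arylmethyl dialkyl alkyne joined to a β-quaternary keto aldehyde.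

Step 14
Reactants: 22 (2R,3S,4S)-3-[(2S,3E)-5-{2,6-bis[(tert-butyldimethylsilyl)oxy]-3-chloro-4-methylphenyl}-3-methyl-2-[(triethylsilyl)oxy]pent-3-en-1-yl]-2,3,4-trimethylcyclohexan-1-one
Product: 23 (2R,3S,4S)-3-[(2S,3E)-5-(3-chloro-2,6-dihydroxy-4-methylphenyl)-2-hydroxy-3-methylpent-3-en-1-yl]-2,3,4-trimethylcyclohexan-1-one
Conditions: TBAF (3.5 equiv), AcOH (3.5 equiv), THF, 0 °C → rt
Reagents that add atoms: none
Why: Fluoride-induced desilylation removes the two aryl silyl ethers and the secondary triethylsilyl ether, and the acetic acid buffer keeps the ketone α-centre and the allylic alcohol away from base.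

Step 15
Reactants: 23 (2R,3S,4S)-3-[(2S,3E)-5-(3-chloro-2,6-dihydroxy-4-methylphenyl)-2-hydroxy-3-methylpent-3-en-1-yl]-2,3,4-trimethylcyclohexan-1-one
Product: 24 2-chloro-5-hydroxy-6-[(2E,4S)-4-hydroxy-3-methyl-5-[(1S,2R,6S)-1,2,6-trimethyl-3-oxocyclohexyl]pent-2-en-1-yl]-3-methylcyclohexa-2,5-diene-1,4-dione
Conditions: K2[ON(SO3)2] (2.5 equiv), KH2PO4 buffer (pH 6), acetone–H2O, 0 °C → rt
Reagents that add atoms: potassium nitrosodisulfonate, [K+].[K+].[O]N(S(=O)(=O)[O-])S(=O)(=O)[O-]
Why: Teuber oxidation, in which the aryloxyl radical is trapped by a second nitrosodisulfonate at the only unsubstituted ring carbon (para to one hydroxyl, ortho to the other) and imidodisulfonate is lost, gives the 2-hydroxy-1,4-benzoquinone without touching the alkene, the carbinol or the ketone.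

## Compound list

1 | propanal | CCC=O | starting material
2 | but-3-en-2-one (methyl vinyl ketone) | CC(=O)C=C | starting material
3 | (2S)-2-methyl-5-oxohexanal | C[C@H](C=O)CCC(C)=O | intermediate
4 | (4S)-3-hydroxy-4-methylcyclohexan-1-one (aldol adduct, both C3 epimers) | C[C@H]1CCC(=O)CC1O | intermediate
5 | (4S)-4-methylcyclohex-2-en-1-one | C[C@@H]1C=CC(=O)CC1 | intermediate
6 | trimethyl{[(3R,4S)-4-methyl-3-(prop-2-en-1-yl)cyclohex-1-en-1-yl]oxy}silane | C=CC[C@@H]1[C@@H](C)CCC(O[Si](C)(C)C)=C1 | intermediate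
7 | (4S)-4-methyl-3-(prop-2-en-1-yl)cyclohex-2-en-1-one | C=CCC1=CC(=O)CC[C@@H]1C | intermediate
8 | {[(3S,4S)-3,4-dimethyl-3-(prop-2-en-1-yl)cyclohex-1-en-1-yl]oxy}trimethylsilane | C=CC[C@@]1(C)[C@@H](C)CCC(O[Si](C)(C)C)=C1 | intermediate
9 | lithium (3S,4S)-3,4-dimethyl-3-(prop-2-en-1-yl)cyclohex-1-en-1-olate | C=CC[C@@]1(C)[C@@H](C)CCC(O[Li])=C1 | intermediate
10 | (2R,3S,4S)-2,3,4-trimethyl-3-(prop-2-en-1-yl)cyclohexan-1-one | C=CC[C@@]1(C)[C@@H](C)CCC(=O)[C@@H]1C | intermediate
11 | (2R,3S,4S)-2,3,4-trimethyl-3-(1,2,4-trioxolan-3-ylmethyl)cyclohexan-1-one (both epimers at the trioxolane carbon) | C1(C[C@@]2(C)[C@@H](C)CCC(=O)[C@@H]2C)OCOO1 | intermediate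
12 | 2-[(1S,2R,6S)-1,2,6-trimethyl-3-oxocyclohexyl]acetaldehyde | O=CC[C@@]1(C)[C@@H](C)CCC(=O)[C@@H]1C | intermediate
13 | 5-methylbenzene-1,3-diol (orcinol) | Cc1cc(O)cc(O)c1 | starting material
14 | disodium 5-methylbenzene-1,3-diolate | Cc1cc([O-])cc([O-])c1.[Na+].[Na+] | intermediate
15 | 1,3-bis(methoxymethoxy)-5-methylbenzene | Cc1cc(OCOC)cc(OCOC)c1 | intermediate
16 | 1-bromobut-2-yne | CC#CCBr | starting material
17 | [2,6-bis(methoxymethoxy)-4-methylphenyl]lithium | Cc1cc(OCOC)c([Li])c(OCOC)c1 | intermediate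
18 | 2-(but-2-yn-1-yl)-1,3-bis(methoxymethoxy)-5-methylbenzene | CC#CCc1c(OCOC)cc(C)cc1OCOC | intermediate
19 | 2-(but-2-yn-1-yl)-5-methylbenzene-1,3-diol | CC#CCc1c(O)cc(C)cc1O | intermediate
20 | 2-(but-2-yn-1-yl)-4-chloro-5-methylbenzene-1,3-diol | CC#CCc1c(O)cc(C)c(Cl)c1O | intermediate
21 | {[2-(but-2-yn-1-yl)-4-chloro-5-methyl-1,3-phenylene]bis(oxy)}bis[tert-butyl(dimethyl)silane] | CC#CCc1c(O[Si](C)(C)C(C)(C)C)cc(C)c(Cl)c1O[Si](C)(C)C(C)(C)C | intermediate
22 | (2R,3S,4S)-3-[(2S,3E)-5-{2,6-bis[(tert-butyldimethylsilyl)oxy]-3-chloro-4-methylphenyl}-3-methyl-2-[(triethylsilyl)oxy]pent-3-en-1-yl]-2,3,4-trimethylcyclohexan-1-one | Cc1cc(O[Si](C)(C)C(C)(C)C)c(C/C=C(\C)[C@@H](O[Si](CC)(CC)CC)C[C@@]2(C)[C@@H](C)CCC(=O)[C@@H]2C)c(O[Si](C)(C)C(C)(C)C)c1Cl | intermediate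
23 | (2R,3S,4S)-3-[(2S,3E)-5-(3-chloro-2,6-dihydroxy-4-methylphenyl)-2-hydroxy-3-methylpent-3-en-1-yl]-2,3,4-trimethylcyclohexan-1-one | Cc1cc(O)c(C/C=C(\C)[C@@H](O)C[C@@]2(C)[C@@H](C)CCC(=O)[C@@H]2C)c(O)c1Cl | intermediate
24 | 2-chloro-5-hydroxy-6-[(2E,4S)-4-hydroxy-3-methyl-5-[(1S,2R,6S)-1,2,6-trimethyl-3-oxocyclohexyl]pent-2-en-1-yl]-3-methylcyclohexa-2,5-diene-1,4-dione | CC1=C(Cl)C(=O)C(C/C=C(\C)[C@@H](O)C[C@@]2(C)[C@@H](C)CCC(=O)[C@@H]2C)=C(O)C1=O | target

## Step count and risks

Total step count: 15. Longest linear sequence: 10 steps (steps 1 to 7, then 13 to 15); the arene branch is 5 steps (8 to 12).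

Three steps most likely to fail:

Step 6 (C2 methylation). The enolate carbon is neopentyl-like, so proton transfer to the product could lead to methylation at C6 or to loss of the kinetically set C2 configuration, which is estimated to be the less stable epimer. The fallback sets out from 8 and comes back at 10, and replaces enolate alkylation by cyclopropanation. Et2Zn/CH2I2 in CH2Cl2 at 0 °C adds methylene to the electron-rich enol ether double bond, anti to the pseudoaxial allyl group, and gives trimethyl{[(1S,4S,5S,6R)-4,5-dimethyl-5-(prop-2-en-1-yl)bicyclo[4.1.0]heptan-1-yl]oxy}silane F1. Catalytic p-TsOH in MeOH at rt then opens the siloxycyclopropane at the C1–CH2 bond to give 10; the new methyl is the former cyclopropane methylene and C2 never passes through an enolate.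

Step 9 (propargylation of the aryllithium). Attack at the far alkyne carbon would give an allene, and the propargylic bromide can also be deprotonated. The fallback sets out from 15 (lithiated to 17 as before) and comes back at 18, and builds the terminal methyl last. Aryllithium 17 and 3-bromo-1-(trimethylsilyl)prop-1-yne (THF, −78 °C → rt) give {3-[2,6-bis(methoxymethoxy)-4-methylphenyl]prop-1-yn-1-yl}trimethylsilane F2, the silyl group blocking attack at the remote alkyne carbon. K2CO3 in MeOH gives 1,3-bis(methoxymethoxy)-5-methyl-2-(prop-2-yn-1-yl)benzene F3. n-BuLi (THF, −78 °C) gives {3-[2,6-bis(methoxymethoxy)-4-methylphenyl]prop-1-yn-1-yl}lithium F4, which MeI converts into 18.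

Step 13 (the proposed new coupling). Possible failures are C–C bond formation at the wrong alkyne carbon, weak facial control at the aldehyde, and insertion of zerovalent nickel into the aryl chloride. The fallback uses known chemistry, sets out from 21 (with 12) and comes back at 23. Hydrozirconation of 21 with excess Cp2Zr(H)Cl (THF, 50 °C, so that zirconium settles on the methyl-bearing carbon) gives chlorobis(cyclopentadienyl){(2E)-4-[2,6-bis(tert-butyldimethylsilyloxy)-3-chloro-4-methylphenyl]but-2-en-2-yl}zirconium F5. Iodine converts it with retention into {[4-chloro-2-[(2E)-3-iodobut-2-en-1-yl]-5-methyl-1,3-phenylene]bis(oxy)}bis[tert-butyl(dimethyl)silane] F6. An asymmetric Nozaki–Hiyama–Kishi coupling of F6 with 12 (CrCl2 3 equiv, NiCl2 2 mol%, (R)-N-[2-(4-isopropyl-4,5-dihydrooxazol-2-yl)-6-methylphenyl]methanesulfonamide or its antipode as needed for the 2S alcohol, Et3N, THF, rt) is aldehyde-selective and leaves the aryl chloride alone. It gives (2R,3S,4S)-3-[(2S,3E)-5-{2,6-bis[(tert-butyldimethylsilyl)oxy]-3-chloro-4-methylphenyl}-2-hydroxy-3-methylpent-3-en-1-yl]-2,3,4-trimethylcyclohexan-1-one F7, which under the conditions of step 14 gives 23.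

## Further compounds

F1 | step 6 | trimethyl{[(1S,4S,5S,6R)-4,5-dimethyl-5-(prop-2-en-1-yl)bicyclo[4.1.0]heptan-1-yl]oxy}silane | C=CC[C@@]1(C)[C@@H](C)CC[C@]2(O[Si](C)(C)C)C[C@H]12
F2 | step 9 | {3-[2,6-bis(methoxymethoxy)-4-methylphenyl]prop-1-yn-1-yl}trimethylsilane | C[Si](C)(C)C#CCc1c(OCOC)cc(C)cc1OCOC
F3 | step 9 | 1,3-bis(methoxymethoxy)-5-methyl-2-(prop-2-yn-1-yl)benzene | C#CCc1c(OCOC)cc(C)cc1OCOC
F4 | step 9 | {3-[2,6-bis(methoxymethoxy)-4-methylphenyl]prop-1-yn-1-yl}lithium | [Li]C#CCc1c(OCOC)cc(C)cc1OCOC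
F5 | step 13 | chlorobis(cyclopentadienyl){(2E)-4-[2,6-bis(tert-butyldimethylsilyloxy)-3-chloro-4-methylphenyl]but-2-en-2-yl}zirconium | C/C(=C\Cc1c(O[Si](C)(C)C(C)(C)C)cc(C)c(Cl)c1O[Si](C)(C)C(C)(C)C)[Zr](Cl)(C1C=CC=C1)C1C=CC=C1
F6 | step 13 | {[4-chloro-2-[(2E)-3-iodobut-2-en-1-yl]-5-methyl-1,3-phenylene]bis(oxy)}bis[tert-butyl(dimethyl)silane] | C/C(I)=C\Cc1c(O[Si](C)(C)C(C)(C)C)cc(C)c(Cl)c1O[Si](C)(C)C(C)(C)C
F7 | step 13 | (2R,3S,4S)-3-[(2S,3E)-5-{2,6-bis[(tert-butyldimethylsilyl)oxy]-3-chloro-4-methylphenyl}-2-hydroxy-3-methylpent-3-en-1-yl]-2,3,4-trimethylcyclohexan-1-one | Cc1cc(O[Si](C)(C)C(C)(C)C)c(C/C=C(\C)[C@@H](O)C[C@@]2(C)[C@@H](C)CCC(=O)[C@@H]2C)c(O[Si](C)(C)C(C)(C)C)c1Cl
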